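**Retrosynthetic overview**
1. The (1E,3E)-diene is cut at the double bond next to the isocoumarin (Horner–Wadsworth–Emmons): phosphonate 20 plus oxolanyl enal 12, the enal coming from oxolane-2-carboxylate 9 by reduction and a two-carbon Wittig extension.
2. Enabling feature: in the oxolane ring (O1, C2, C3, C4, C5), C2 carries exactly one exocyclic carbon (the first diene carbon); taken as a carboxyl carbon bonded to O1, it turns the same atoms into a six-membered δ-lactone (O1–C(=O)–C2–C3–C4–C5), and the 2,3-cis/2,5-trans pattern of the oxolane equals a syn-diol lying anti to the methyl group on that lactone after one inversion at C2.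
3. Key disconnection: ring contraction of α-triflyloxy δ-lactone 7 (methanolysis, then displacement of the triflate by the freed ring oxygen with inversion) to ester 9; the lactone comes from (S)-pent-4-en-2-ol by acrylation, ring-closing metathesis and syn-dihydroxylation, so one purchased stereocentre controls the other two.
4. The isocoumarin half comes from methyl orsellinate: chlorination, silylation, lateral lithiation–acylation, acid-catalysed enol lactonisation and Arbuzov reaction.
5. Order of ring formation: benzene ring purchased; six-membered lactone (metathesis), then oxolane (ring contraction); separately the pyranone ring of the isocoumarin (enol lactonisation); the halves are joined last and all silyl groups leave in one step.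

Key step: step 5

Remark on the chemistry: 1, 2, 11, 13 and 16 are taken as purchased materials, and locants in the text follow the systematic name of the compound under discussion.

**Step 1**
Reactants: 1 (2S)-pent-4-en-2-ol; 2 prop-2-enoyl chloride
Product: 3 (2S)-pent-4-en-2-yl prop-2-enoate
Conditions: Et3N, DMAP (cat.), CH2Cl2, 0 °C → rt
Reagents that add atoms: none
Why: DMAP-catalysed O-acylation of the secondary alcohol with the acid chloride leaves the stereocentre untouched, and it is carried through as C5 of the oxolane.

**Step 2**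
Reactants: 3 (2S)-pent-4-en-2-yl prop-2-enoate
Product: 4 (6S)-6-methyl-5,6-dihydro-2H-pyran-2-one
Conditions: second-generation Grubbs catalyst (H2IMes)(PCy3)Cl2Ru=CHPh (3 mol %), CH2Cl2 (high dilution), 40 °C
Reagents that add atoms: none
Why: Ring-closing olefin metathesis of the acrylate closes the six-membered α,β-unsaturated δ-lactone with loss of ethene, a standard entry to 6-substituted 5,6-dihydropyran-2-ones.

**Step 3**
Reactants: 4 (6S)-6-methyl-5,6-dihydro-2H-pyran-2-one
Product: 5 (3S,4S,6S)-3,4-dihydroxy-6-methyloxan-2-one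
Conditions: OsO4 (2 mol %), NMO, acetone/H2O, 0 °C → rt
Reagents that add atoms: osmium tetroxide, O=[Os](=O)(=O)=O; 4-methylmorpholine N-oxide, C[N+]1([O-])CCOCC1; water, O
Why: Catalytic osmium tetroxide syn-dihydroxylation of the half-chair lactone should occur on the face anti to the pseudo-equatorial 6-methyl group, as is usual for 6-substituted 5,6-dihydropyran-2-ones, so C3 and C4 are set under substrate control with both hydroxyls cis to each other and trans to the methyl group.

**Step 4**
Reactants: 5 (3S,4S,6S)-3,4-dihydroxy-6-methyloxan-2-one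
Product: 7 (3S,4S,6S)-4-[(tert-butyldimethylsilyl)oxy]-6-methyl-2-oxooxan-3-yl trifluoromethanesulfonate, via monotriflate 6 (not isolated)
Conditions: Tf2O (1.05 equiv), pyridine, CH2Cl2, −40 °C; then TBSOTf, 2,6-lutidine, −40 → 0 °C
Reagents that add atoms: trifluoromethanesulfonic anhydride, O=S(=O)(OS(=O)(=O)C(F)(F)F)C(F)(F)F; tert-butyldimethylsilyl trifluoromethanesulfonate, CC(C)(C)[Si](C)(C)OS(=O)(=O)C(F)(F)F
Why: Regioselective O-sulfonylation then O-silylation in one flask, in which the equatorial and more acidic hydroxyl α to the lactone carbonyl is sulfonylated first, as known for α,β-dihydroxy lactones and esters, and the remaining axial hydroxyl is capped as its silyl ether without change at any stereocentre.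

**Step 5**
Reactants: 7 (3S,4S,6S)-4-[(tert-butyldimethylsilyl)oxy]-6-methyl-2-oxooxan-3-yl trifluoromethanesulfonate
Product: 9 methyl (2R,3S,5S)-3-[(tert-butyldimethylsilyl)oxy]-5-methyloxolane-2-carboxylate, via open-chain hydroxy ester 8 (not isolated)
Conditions: K2CO3 (1.2 equiv), MeOH, −20 → 0 °C, short reaction time; aq. NaH2PO4 quench
Reagents that add atoms: methanol, CO
Why: Methoxide adds to the lactone carbonyl of 7, which the α-triflyloxy group makes strongly electrophilic, and ring opening to methyl ester 8 frees the C5 alkoxide, which at once displaces the triflate at C2 by intramolecular SN2 attack and so forms the O–C2 bond of the oxolane. The closest known reaction type is the base-induced ring contraction of 2-O-triflyl aldono-1,5-lactones to 2,5-anhydroaldonate esters (tetrahydrofuran-2-carboxylates). The oxolane ring is closed in the 5-exo-tet mode. The only new stereocentre, C2, is set by inversion of the triflate-bearing carbon, so the syn-diol geometry of 5 (both oxygens anti to the methyl group) is translated into the 2,3-cis/2,5-trans pattern of the target while C3 and C5 are untouched. The step needs attack of O5 at C2 rather than epoxide closure from O3, β-elimination or epimerisation of the new α-alkoxy ester: the silyl ether blocks O3, the tether allows only five-membered closure at the activated α-carbon, and low temperature with a short reaction time should keep the kinetically formed cis ester from equilibrating.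

**Step 6**
Reactants: 9 methyl (2R,3S,5S)-3-[(tert-butyldimethylsilyl)oxy]-5-methyloxolane-2-carboxylate
Product: 10 (2R,3S,5S)-3-[(tert-butyldimethylsilyl)oxy]-5-methyloxolane-2-carbaldehyde
Conditions: i-Bu2AlH (1.1 equiv), CH2Cl2, −78 °C; aq. KNaC4H4O6 work-up
Reagents that add atoms: none
Why: Partial hydride reduction of the α-alkoxy methyl ester stops at the aldehyde because the chelated tetrahedral aluminium hemiacetal survives at −78 °C until work-up, and the non-basic conditions should leave the cis C2 centre unchanged.

**Step 7**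
Reactants: 10 (2R,3S,5S)-3-[(tert-butyldimethylsilyl)oxy]-5-methyloxolane-2-carbaldehyde; 11 (triphenylphosphoranylidene)acetaldehyde
Product: 12 (2E)-3-[(2S,3S,5S)-3-[(tert-butyldimethylsilyl)oxy]-5-methyloxolan-2-yl]prop-2-enal
Conditions: toluene, 60 °C
Reagents that add atoms: none
Why: Wittig olefination with the stabilised formylmethylene ylide under neutral conditions should give the (E)-enal selectively and not epimerise the α-alkoxy aldehyde.

**Step 8**
Reactants: 13 methyl 2,4-dihydroxy-6-methylbenzoate
Product: 14 methyl 3-chloro-4,6-dihydroxy-2-methylbenzoate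
Conditions: SO2Cl2 (1.0 equiv), Et2O, 0 °C
Reagents that add atoms: sulfuryl chloride, ClS(Cl)(=O)=O
Why: Electrophilic aromatic chlorination of the resorcinol ring should go to C5 of 13, between the methyl group and the 4-hydroxyl and para to the hydrogen-bonded 2-hydroxyl, the usual position for orsellinates.

**Step 9**
Reactants: 14 methyl 3-chloro-4,6-dihydroxy-2-methylbenzoate
Product: 15 methyl 3-chloro-2-methyl-4,6-bis[(triisopropylsilyl)oxy]benzoate
Conditions: TIPSOTf (2.4 equiv), 2,6-lutidine, CH2Cl2, 0 °C → rt
Reagents that add atoms: triisopropylsilyl trifluoromethanesulfonate, CC(C)[Si](OS(=O)(=O)C(F)(F)F)(C(C)C)C(C)C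
Why: O-Silylation of both phenols with the silyl triflate and a hindered base gives robust aryl silyl ethers that should tolerate the later amide base, acid and heat and leave with fluoride at the end.

**Step 10**
Reactants: 15 methyl 3-chloro-2-methyl-4,6-bis[(triisopropylsilyl)oxy]benzoate; 16 2-chloro-N-methoxy-N-methylacetamide
Product: 18 methyl 3-chloro-2-(3-chloro-2-oxopropyl)-4,6-bis[(triisopropylsilyl)oxy]benzoate, via benzylic organolithium 17 (not isolated)
Conditions: LiN(i-Pr)2 (1.1 equiv), THF, −78 °C; then 16, −78 °C; aq. HCl (1 M) quench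
Reagents that add atoms: none
Why: Lateral lithiation of the ortho-toluate methyl group followed by acylation with the N-methoxy-N-methylamide (Weinreb ketone synthesis) should stop at the ketone because the chelated tetrahedral adduct persists until the quench, as in the known acylation of ester enolates with this chloroacetamide.

**Step 11**
Reactants: 18 methyl 3-chloro-2-(3-chloro-2-oxopropyl)-4,6-bis[(triisopropylsilyl)oxy]benzoate
Product: 19 5-chloro-3-(chloromethyl)-6,8-bis[(triisopropylsilyl)oxy]-1H-isochromen-1-one
Conditions: p-TsOH·H2O (cat.), toluene, 80 °C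
Reagents that add atoms: none
Why: Acid-catalysed enol lactonisation, in which the enol oxygen of the benzylic ketone attacks the neighbouring methyl ester with loss of methanol, closes the pyranone ring of the isocoumarin, while base, which would favour C-acylation to a naphthol, is avoided.

**Step 12**
Reactants: 19 5-chloro-3-(chloromethyl)-6,8-bis[(triisopropylsilyl)oxy]-1H-isochromen-1-one
Product: 20 diethyl ({5-chloro-1-oxo-6,8-bis[(triisopropylsilyl)oxy]-1H-isochromen-3-yl}methyl)phosphonate
Conditions: P(OEt)3, NaI (cat.), 120 °C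
Reagents that add atoms: triethyl phosphite, CCOP(OCC)OCC
Why: Michaelis–Arbuzov reaction of the allylic chloride with triethyl phosphite, helped by catalytic iodide exchange, should give the phosphonate.

**Step 13**
Reactants: 20 diethyl ({5-chloro-1-oxo-6,8-bis[(triisopropylsilyl)oxy]-1H-isochromen-3-yl}methyl)phosphonate; 12 (2E)-3-[(2S,3S,5S)-3-[(tert-butyldimethylsilyl)oxy]-5-methyloxolan-2-yl]prop-2-enal
Product: 22 5-chloro-3-{(1E,3E)-4-[(2S,3S,5S)-3-[(tert-butyldimethylsilyl)oxy]-5-methyloxolan-2-yl]buta-1,3-dien-1-yl}-6,8-bis[(triisopropylsilyl)oxy]-1H-isochromen-1-one, via lithiated phosphonate 21 (not isolated)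
Conditions: LiN(SiMe3)2, THF, −78 °C; then 12, −78 → 0 °C
Reagents that add atoms: none
Why: Horner–Wadsworth–Emmons olefination of the conjugated phosphonate anion with the (E)-enal should form the second double bond with the (E)-selectivity typical of stabilised phosphonates, and the low temperature and non-nucleophilic amide base should spare the lactone, the aryl silyl ethers and the allylic C2 centre.

**Step 14**
Reactants: 22 5-chloro-3-{(1E,3E)-4-[(2S,3S,5S)-3-[(tert-butyldimethylsilyl)oxy]-5-methyloxolan-2-yl]buta-1,3-dien-1-yl}-6,8-bis[(triisopropylsilyl)oxy]-1H-isochromen-1-one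
Product: 23 5-chloro-6,8-dihydroxy-3-{(1E,3E)-4-[(2S,3S,5S)-3-hydroxy-5-methyloxolan-2-yl]buta-1,3-dien-1-yl}-1H-isochromen-1-one
Conditions: Bu4NF, AcOH, THF, 0 °C → rt
Reagents that add atoms: none
Why: Fluoride-mediated desilylation buffered with acetic acid should cleave the two aryl silyl ethers and the secondary silyl ether in one operation, without acid that could ionise the dienylic C2–O bond or strong base that could open the lactone.

**Compound list**
1 | (2S)-pent-4-en-2-ol | C[C@H](O)CC=C | starting material
2 | prop-2-enoyl chloride (acryloyl chloride) | C=CC(Cl)=O | starting material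
3 | (2S)-pent-4-en-2-yl prop-2-enoate | C[C@H](OC(=O)C=C)CC=C | intermediate
4 | (6S)-6-methyl-5,6-dihydro-2H-pyran-2-one | C[C@H]1CC=CC(=O)O1 | intermediate
5 | (3S,4S,6S)-3,4-dihydroxy-6-methyloxan-2-one | C[C@H]1C[C@H](O)[C@H](O)C(=O)O1 | intermediate
6 | (3S,4S,6S)-4-hydroxy-6-methyl-2-oxooxan-3-yl trifluoromethanesulfonate (not isolated) | C[C@H]1C[C@H](O)[C@H](OS(=O)(=O)C(F)(F)F)C(=O)O1 | intermediate
7 | (3S,4S,6S)-4-[(tert-butyldimethylsilyl)oxy]-6-methyl-2-oxooxan-3-yl trifluoromethanesulfonate | C[C@H]1C[C@H](O[Si](C)(C)C(C)(C)C)[C@H](OS(=O)(=O)C(F)(F)F)C(=O)O1 | intermediate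
8 | methyl (2S,3S,5S)-3-[(tert-butyldimethylsilyl)oxy]-5-hydroxy-2-[(trifluoromethanesulfonyl)oxy]hexanoate (formed as its alkoxide, not isolated) | C[C@H](O)C[C@H](O[Si](C)(C)C(C)(C)C)[C@H](OS(=O)(=O)C(F)(F)F)C(=O)OC | intermediate
9 | methyl (2R,3S,5S)-3-[(tert-butyldimethylsilyl)oxy]-5-methyloxolane-2-carboxylate | C[C@H]1C[C@H](O[Si](C)(C)C(C)(C)C)[C@H](C(=O)OC)O1 | intermediate
10 | (2R,3S,5S)-3-[(tert-butyldimethylsilyl)oxy]-5-methyloxolane-2-carbaldehyde | C[C@H]1C[C@H](O[Si](C)(C)C(C)(C)C)[C@H](C=O)O1 | intermediate
11 | (triphenylphosphoranylidene)acetaldehyde | O=CC=P(c1ccccc1)(c1ccccc1)c1ccccc1 | starting material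
12 | (2E)-3-[(2S,3S,5S)-3-[(tert-butyldimethylsilyl)oxy]-5-methyloxolan-2-yl]prop-2-enal | C[C@H]1C[C@H](O[Si](C)(C)C(C)(C)C)[C@H](/C=C/C=O)O1 | intermediate
13 | methyl 2,4-dihydroxy-6-methylbenzoate (methyl orsellinate) | COC(=O)c1c(C)cc(O)cc1O | starting material
14 | methyl 3-chloro-4,6-dihydroxy-2-methylbenzoate | COC(=O)c1c(C)c(Cl)c(O)cc1O | intermediate
15 | methyl 3-chloro-2-methyl-4,6-bis[(triisopropylsilyl)oxy]benzoate | COC(=O)c1c(C)c(Cl)c(O[Si](C(C)C)(C(C)C)C(C)C)cc1O[Si](C(C)C)(C(C)C)C(C)C | intermediate
16 | 2-chloro-N-methoxy-N-methylacetamide | CON(C)C(=O)CCl | starting material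
17 | {2-chloro-6-(methoxycarbonyl)-3,5-bis[(triisopropylsilyl)oxy]phenyl}methyllithium (not isolated) | [Li]Cc1c(Cl)c(O[Si](C(C)C)(C(C)C)C(C)C)cc(O[Si](C(C)C)(C(C)C)C(C)C)c1C(=O)OC | intermediate
18 | methyl 3-chloro-2-(3-chloro-2-oxopropyl)-4,6-bis[(triisopropylsilyl)oxy]benzoate | COC(=O)c1c(CC(=O)CCl)c(Cl)c(O[Si](C(C)C)(C(C)C)C(C)C)cc1O[Si](C(C)C)(C(C)C)C(C)C | intermediate
19 | 5-chloro-3-(chloromethyl)-6,8-bis[(triisopropylsilyl)oxy]-1H-isochromen-1-one | ClCc1cc2c(Cl)c(O[Si](C(C)C)(C(C)C)C(C)C)cc(O[Si](C(C)C)(C(C)C)C(C)C)c2c(=O)o1 | intermediate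
20 | diethyl ({5-chloro-1-oxo-6,8-bis[(triisopropylsilyl)oxy]-1H-isochromen-3-yl}methyl)phosphonate | CCOP(=O)(OCC)Cc1cc2c(Cl)c(O[Si](C(C)C)(C(C)C)C(C)C)cc(O[Si](C(C)C)(C(C)C)C(C)C)c2c(=O)o1 | intermediate
21 | α-lithio derivative of phosphonate 20 (lithium on the carbon between phosphorus and the isocoumarin; not isolated) | CCOP(=O)(OCC)C([Li])c1cc2c(Cl)c(O[Si](C(C)C)(C(C)C)C(C)C)cc(O[Si](C(C)C)(C(C)C)C(C)C)c2c(=O)o1 | intermediate
22 | 5-chloro-3-{(1E,3E)-4-[(2S,3S,5S)-3-[(tert-butyldimethylsilyl)oxy]-5-methyloxolan-2-yl]buta-1,3-dien-1-yl}-6,8-bis[(triisopropylsilyl)oxy]-1H-isochromen-1-one | C[C@H]1C[C@H](O[Si](C)(C)C(C)(C)C)[C@H](/C=C/C=C/c2cc3c(Cl)c(O[Si](C(C)C)(C(C)C)C(C)C)cc(O[Si](C(C)C)(C(C)C)C(C)C)c3c(=O)o2)O1 | intermediate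
23 | 5-chloro-6,8-dihydroxy-3-{(1E,3E)-4-[(2S,3S,5S)-3-hydroxy-5-methyloxolan-2-yl]buta-1,3-dien-1-yl}-1H-isochromen-1-one | C[C@H]1C[C@H](O)[C@H](/C=C/C=C/c2cc3c(Cl)c(O)cc(O)c3c(=O)o2)O1 | target

**Totals**
Total step count: 14. Longest linear sequence: 9 steps (steps 1–7, 13 and 14, from 1).

**Steps most likely to fail**

Step 4. What may go wrong: loss of regiocontrol in the sulfonylation (reaction at the axial hydroxyl or at both hydroxyls), which would put the leaving group on the wrong carbon. The fallback sets out from 5 and comes back at 9; it activates both oxygens together instead of telling them apart. Diol 5 with SOCl2 and pyridine in CH2Cl2 at 0 °C should give the cyclic sulfite F1, and oxidation with catalytic RuCl3 and NaIO4 in MeCN/H2O the cyclic sulfate F2. With K2CO3 in MeOH at −20 °C the lactone is opened, and the freed alkoxide can reach only the α-carbon of the cyclic sulfate in a five-membered closure. This should give the potassium sulfate monoester F3 of the ring-contracted ester with the same inversion at C2. Catalytic H2SO4 in wet THF should then hydrolyse it to the hydroxy ester F4, and TBSCl with imidazole in DMF should give 9.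

Step 5. What may go wrong: epimerisation at C2 of the kinetically formed 2,3-cis ester in the carbonate/methoxide medium, β-elimination of the silyloxy group, or migration of the silyl group to the freed alkoxide followed by epoxide closure. The fallback sets out from 7 and comes back at 10; it moves the contraction to the hemiacetal oxidation level, where neither an alkoxide base nor an ester enolate is involved. Reduction of 7 with i-Bu2AlH in CH2Cl2 at −78 °C should give the lactol triflate F5. With NaHCO3 in aqueous MeCN at room temperature the ring oxygen (or the hydroxyl of the open hydroxy aldehyde form) should displace the neighbouring triflate with inversion, as in the ring contraction that accompanies deamination of 2-amino-2-deoxypyranoses. This should give aldehyde 10 directly, so ester 9 and step 6 are bypassed.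

Step 13. What may go wrong: low (E)-selectivity in the olefination, or base-induced γ-deprotonation of the enal with loss of configuration at C2 of the oxolane or ring-opening β-elimination. The fallback sets out from 10 and 20 and comes back at 22; it joins the diene at its central single bond by a Heck reaction under weakly basic conditions. Takai olefination of aldehyde 10 (CrCl2, CHI3, THF, 0 °C) should give the (E)-iodoalkene F6. Phosphonate 20 with aqueous formaldehyde and K2CO3 in THF should give the 3-vinylisocoumarin F7. Coupling of the two (Pd(OAc)2, Bu4NCl, NaHCO3, DMF, 40 °C) should give 22 with retention of the iodoalkene geometry and an (E)-configured new double bond.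

**Further compounds**
F1 | step 4 | cyclic sulfite of diol 5 (3,4-O-sulfinyl derivative, both epimers at sulfur) | C[C@H]1C[C@@H]2OS(=O)O[C@@H]2C(=O)O1
F2 | step 4 | cyclic sulfate of diol 5 (3,4-O-sulfonyl derivative) | C[C@H]1C[C@@H]2OS(=O)(=O)O[C@@H]2C(=O)O1
F3 | step 4 | potassium (2R,3S,5S)-2-(methoxycarbonyl)-5-methyloxolan-3-yl sulfate | C[C@H]1C[C@H](OS(=O)(=O)[O-])[C@H](C(=O)OC)O1.[K+]
F4 | step 4 | methyl (2R,3S,5S)-3-hydroxy-5-methyloxolane-2-carboxylate | C[C@H]1C[C@H](O)[C@H](C(=O)OC)O1
F5 | step 5 | (3S,4S,6S)-4-[(tert-butyldimethylsilyl)oxy]-2-hydroxy-6-methyloxan-3-yl trifluoromethanesulfonate (lactol, both anomers) | C[C@H]1C[C@H](O[Si](C)(C)C(C)(C)C)[C@H](OS(=O)(=O)C(F)(F)F)C(O)O1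
F6 | step 13 | (2S,3S,5S)-3-[(tert-butyldimethylsilyl)oxy]-2-[(E)-2-iodoethenyl]-5-methyloxolane | C[C@H]1C[C@H](O[Si](C)(C)C(C)(C)C)[C@H](/C=C/I)O1
F7 | step 13 | 5-chloro-3-ethenyl-6,8-bis[(triisopropylsilyl)oxy]-1H-isochromen-1-one | C=Cc1cc2c(Cl)c(O[Si](C(C)C)(C(C)C)C(C)C)cc(O[Si](C(C)C)(C(C)C)C(C)C)c2c(=O)o1
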